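**Retrosynthetic overview**

1. Azulene numbering is used for the core (C1 carbinol, C3 isopropyl carbinol, C3a–H, C4 ester carbon, C6(CH3)=C7, C8a–CH3). Late steps: C1–OH from the ketone, the C4 ester from C4–OH, C4–OH by hydroxyl-directed reduction of the ketone, C6=C7 by 1,4-hydrogenation of a C5–C8 diene.
2. Key disconnection: the seven-membered ring is the benzene ring of a 2-oxy-4-methylphenyl group (C3a, C4, C5, C6, C7, C8) into which one carbene carbon (C8a, carrying the methyl) is inserted between C3a and C8 by an intramolecular Buchner reaction of a 2-diazo-3-ketone. The same event closes the cyclopentanone (bond C8a–C3a).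
3. Enabling feature: C3a, C4–O and C6–CH3 are 1,2,4-related on the seven-membered ring exactly as the acylated carbon, OH and CH3 are in ortho-acylated m-cresol. The oxygenated C1 is next to the methylated ring-fusion carbon C8a, as in an α-diazo ketone. The C3 and C4 oxygens are 1,3-related, so one silylene ties them into a temporary ring that passes the C3 configuration on to C8a.
4. Precursor: m-cresol → 4-isopropyl-7-methylcoumarin (Pechmann) → enantioselective conjugate borylation (sets C3) → amide → silylene → ethyl ketone → diazo transfer.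
5. Ring order: benzene ring (m-cresol) → temporary dioxasiline ring → cyclopentanone and cycloheptatriene together in the key step → dioxasiline removed one step later.

Key step: step 7

Remark: the copper-catalysed borylation is assumed to give either enantiomer by choice of the ligand antipode; the antipode that leads to the (R)-carbinol is used.

**Step 1**
Reactants: 1 3-methylphenol (m-cresol); 2 ethyl 4-methyl-3-oxopentanoate
Product: 3 4-isopropyl-7-methyl-2H-chromen-2-one
Conditions: conc. H2SO4, 0 °C to rt
Reagents that add atoms: ethyl 4-methyl-3-oxopentanoate (2), CCOC(=O)CC(=O)C(C)C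
Why: Pechmann condensation: acid-mediated transesterification of the β-keto ester by the phenol, ring closure onto the position ortho to oxygen and para to methyl (the less hindered activated site, as in the known formation of 4,7-dimethylcoumarin from m-cresol) and dehydration should give the 7-methylcoumarin.

**Step 2**
Reactants: 3 4-isopropyl-7-methyl-2H-chromen-2-one; 4 bis(pinacolato)diboron
Product: 5 (4S)-4-isopropyl-7-methyl-4-(4,4,5,5-tetramethyl-1,3,2-dioxaborolan-2-yl)chroman-2-one
Conditions: CuCl (5 mol %), NaOt-Bu (10 mol %), Josiphos ligand (R)-1-[(S)-2-(diphenylphosphino)ferrocenyl]ethyldicyclohexylphosphine or its enantiomer (6 mol %, antipode chosen for 4S), t-BuOH (2 equiv), THF, rt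
Reagents that add atoms: bis(pinacolato)diboron (4), CC1(C)OB(OC1(C)C)B1OC(C)(C)C(C)(C)O1
Why: Copper-catalysed enantioselective conjugate borylation of a β,β-disubstituted unsaturated ester: the ligated Cu–Bpin species adds across C3=C4 of the coumarin with boron on the β-carbon, the copper enolate is protonated by t-BuOH (too hindered to open the aryl lactone), and the chiral bisphosphine selects the face of the planar coumarin and so sets the boron-bearing quaternary stereocentre (4S, the later C3 of the target).

**Step 3**
Reactants: 5 (4S)-boryl lactone; 6 morpholine; 7 sodium perborate tetrahydrate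
Product: 9 (3R)-3-hydroxy-3-(2-hydroxy-4-methylphenyl)-4-methyl-1-(morpholin-4-yl)pentan-1-one, via boryl amide 8 (not isolated)
Conditions: morpholine (3 equiv), THF, rt; concentrate; then NaBO3·4H2O, THF/H2O, rt
Reagents that add atoms: morpholine (6), C1COCCN1; sodium perborate (7), [Na+].[Na+].O[B-]1(O)OO[B-](O)(O)OO1
Why: Aminolysis of the aryl ester (a dihydrocoumarin is an active ester) followed by perborate oxidation of the C–B bond, in which carbon migrates from boron to oxygen with retention, should give the tertiary benzylic alcohol (3R) without exposing a β-hydroxy lactone to base.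

**Step 4**
Reactants: 9 (3R)-diol amide; 10 di(propan-2-yl)silanediyl bis(trifluoromethanesulfonate)
Product: 11 2-[(4R)-7-methyl-2,2,4-tri(propan-2-yl)-4H-1,3,2-benzodioxasilin-4-yl]-1-(morpholin-4-yl)ethan-1-one
Conditions: i-Pr2Si(OTf)2 (1.1 equiv), 2,6-lutidine (3 equiv), CH2Cl2, 0 °C to rt
Reagents that add atoms: di(propan-2-yl)silanediyl bis(trifluoromethanesulfonate) (10), CC(C)[Si](OS(=O)(=O)C(F)(F)F)(OS(=O)(=O)C(F)(F)F)C(C)C
Why: Cyclic silylene formation: the bis(triflate) silylates the phenol and then closes onto the 1,3-related tertiary hydroxyl to the six-membered 1,3,2-dioxasiline under buffered, non-ionising conditions, which masks both oxygens and holds the C3–O bond near the arene plane for step 7.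

**Step 5**
Reactants: 11 silylene amide; 12 ethylmagnesium bromide
Product: 13 1-[(4R)-7-methyl-2,2,4-tri(propan-2-yl)-4H-1,3,2-benzodioxasilin-4-yl]butan-2-one
Conditions: EtMgBr (2.5 equiv), THF, 0 °C; aq. NH4Cl
Reagents that add atoms: ethylmagnesium bromide (12), CC[Mg]Br
Why: Ketone synthesis by addition of a Grignard reagent to a morpholine amide (Weinreb-type acylation): the tetrahedral magnesium adduct persists until work-up, so a single ethyl group is transferred, and the hindered dialkoxysilane should be inert at 0 °C.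

**Step 6**
Reactants: 13 ethyl ketone; 14 2,2,2-trifluoroethyl trifluoroacetate; 15 4-acetamidobenzenesulfonyl azide
Product: 17 3-diazo-1-[(4R)-7-methyl-2,2,4-tri(propan-2-yl)-4H-1,3,2-benzodioxasilin-4-yl]butan-2-one, via trifluoroacetyl diketone 16 (not isolated)
Conditions: LiN(SiMe3)2, THF, −78 °C; CF3CO2CH2CF3; dilute aq. HCl wash; then 15, Et3N, H2O (1 equiv), MeCN, rt
Reagents that add atoms: 2,2,2-trifluoroethyl trifluoroacetate (14), FC(F)(F)COC(=O)C(F)(F)F; 4-acetamidobenzenesulfonyl azide (15), CC(=O)Nc1ccc(cc1)S(=O)(=O)N=[N+]=[N-]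
Why: Detrifluoroacetylative (Regitz-type deacylative) diazo transfer: kinetic enolisation occurs at the ethyl CH2 and not at the neopentyl-like CH2 next to the quaternary carbon, Claisen trifluoroacetylation by 14 activates that position in 16, and the sulfonyl azide then delivers N2 while the trifluoroacetyl group leaves as the N-acylsulfonamide, so that of the two reagents only 15 contributes atoms (the two diazo nitrogens) to 17.

**Step 7**
Reactants: 17 diazo ketone
Product: 19 (3R,8aR)-3,4-[di(propan-2-yl)silanediylbis(oxy)]-3-isopropyl-6,8a-dimethyl-3,8a-dihydroazulen-1(2H)-one, via norcaradiene 18 (not isolated)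
Conditions: Rh2(O2CCH(OH)Ph)4 (dirhodium tetramandelate, 1 mol %), CH2Cl2, 40 °C, slow addition of 17
Reagents that add atoms: none
Why: Loss of N2 from 17 at the divalent rhodium carboxylate gives an electrophilic acyl(methyl)carbene complex that cyclopropanates the C3a–C8 bond of the arene to norcaradiene 18, and 6π disrotatory electrocyclic opening of 18 (cleavage of C3a–C8) inserts the carbene carbon C8a between C3a and C8 to give cycloheptatriene 19. The closest known reaction type is the intramolecular Buchner reaction of 1-diazo-4-arylbutan-2-ones to 3,8a-dihydroazulen-1(2H)-ones, which is also known for 2-diazo-3-ketones (8a-methyl products) and for diazo ketone arms on a benzylic carbon of a fused ring. The cyclopentanone is closed by the C8a–C3a bond of the cyclopropanation (three-atom tether, bicyclo[3.1.0] mode), and the seven-membered ring arises from the benzene ring by one-carbon ring expansion in the electrocyclic opening. The only new stereocentre, C8a, is controlled by C3 through the dioxasiline ring: this ring holds the C3–O bond near the arene plane on the side of C4, so the diazo ketone arm and the isopropyl group project to opposite faces of the arene, the carbene can add only from the face of its own arm, and because C1 stays on the tether side of the cyclopropane the methyl group ends on the face of the five-membered ring that carries the C3 oxygen, trans to isopropyl (8aR). The step needs site selectivity for C3a–C8 over C3a–C4 and chemoselectivity for arene addition over 1,2-hydride shift, insertion into the isopropyl C–H and oxonium ylide formation; the first is secured by the ring (addition at C3a–C4 would strain the dioxasiline and meets the substituted ortho carbon), the second by the electron-rich ipso carbon (ortho oxygen, para methyl), the hindered and weakly basic silyl ether oxygen, and slow addition to a carboxylate catalyst.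

**Step 8**
Reactants: 19 silylene-bridged azulenone
Product: 21 (3R,3aR,8aR)-3-hydroxy-3-isopropyl-6,8a-dimethyl-2,3,3a,8a-tetrahydroazulene-1,4-dione, via cis-fused 3a-epimer 20 (not isolated)
Conditions: HF·pyridine, pyridine, THF, 0 °C to rt; then DBU (0.3 equiv), CH2Cl2, rt
Reagents that add atoms: none
Why: Fluoride cleaves the enol Si–O bond and then the tertiary Si–O bond (silyl enol ether cleavage), the freed C4 dienol is C-protonated at C3a, probably first from the face away from isopropyl, and DBU then equilibrates this centre through the C4 enolate to the trans-fused ketone, which should be favoured because C4 is then cis to the C3 hydroxyl (hydrogen bond) instead of eclipsing isopropyl, so that H-3a ends trans to the angular methyl.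

**Step 9**
Reactants: 21 β-hydroxy dienone dione
Product: 22 (3R,3aR,8aR)-3-hydroxy-3-isopropyl-6,8a-dimethyl-2,3,3a,5,8,8a-hexahydroazulene-1,4-dione
Conditions: H2 (50 bar), (η6-naphthalene)Cr(CO)3 (15 mol %), THF, 45 °C
Reagents that add atoms: none
Why: (Arene)Cr(CO)3-catalysed 1,4-hydrogenation of a conjugated s-cis diene: the cyclic diene C5=C6–C7=C8 binds η4 to the zerovalent chromium tricarbonyl fragment and takes up H2 at its termini C5 and C8, which leaves the trisubstituted C6=C7 bond out of conjugation with the C4 ketone (as sorbate esters give 3-hexenoates) and creates no stereocentre.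

**Step 10**
Reactants: 22 β,γ-unsaturated dione
Product: 23 (3R,3aS,4S,8aR)-3,4-dihydroxy-3-isopropyl-6,8a-dimethyl-3,3a,4,5,8,8a-hexahydroazulen-1(2H)-one
Conditions: Me4NBH(OAc)3 (5 equiv), MeCN/AcOH (1:1), −30 °C
Reagents that add atoms: none
Why: Evans–Saksena hydroxyl-directed reduction: the C3 hydroxyl exchanges an acetate on boron and the hydride is delivered through a six-membered transition state to the C4 carbonyl face on the side of C3, which gives the anti 1,3-diol with H-4 trans to H-3a (4S), while the C1 ketone, whose matching face is blocked by the adjacent angular methyl and which this mild reagent does not reduce intermolecularly, should survive.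

**Step 11**
Reactants: 23 diol ketone; 24 4-(chlorocarbonyl)phenyl acetate (4-acetoxybenzoyl chloride)
Product: 25 (3R,3aS,4S,8aR)-3-hydroxy-3-isopropyl-6,8a-dimethyl-1-oxo-1,2,3,3a,4,5,8,8a-octahydroazulen-4-yl 4-acetoxybenzoate
Conditions: 24 (1.3 equiv), Et3N, DMAP (cat.), CH2Cl2, 0 °C to rt
Reagents that add atoms: 4-acetoxybenzoyl chloride (24), CC(=O)Oc1ccc(cc1)C(Cl)=O
Why: DMAP-catalysed acylation with an acid chloride should esterify the only secondary hydroxyl, at C4, because the C3 hydroxyl is tertiary and flanked by isopropyl, and no stereocentre is touched.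

**Step 12**
Reactants: 25 keto ester
Product: 27 (1R,3R,3aS,4S,8aR)-1,3-dihydroxy-3-isopropyl-6,8a-dimethyl-1,2,3,3a,4,5,8,8a-octahydroazulen-4-yl 4-hydroxybenzoate (target), via aryl acetate 26 (not isolated)
Conditions: NaBH4, MeOH/THF, −20 °C; then K2CO3, MeOH, 0 °C to rt
Reagents that add atoms: none
Why: NaBH4 should add to the cyclopentanone from the face opposite to the adjacent angular methyl, as in the reduction of the Hajos–Parrish ketone and of 17-oxo steroids, which gives the C1 hydroxyl cis to that methyl (1R), and methanolysis then removes the phenolic acetate, which is far more labile than the hindered secondary benzoate.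

**Compound list**

1 | 3-methylphenol (m-cresol) | Cc1cccc(O)c1 | starting material
2 | ethyl 4-methyl-3-oxopentanoate | CCOC(=O)CC(=O)C(C)C | starting material
3 | 4-isopropyl-7-methyl-2H-chromen-2-one | CC(C)C1=CC(=O)Oc2cc(C)ccc12 | intermediate
4 | bis(pinacolato)diboron | CC1(C)OB(OC1(C)C)B1OC(C)(C)C(C)(C)O1 | starting material
5 | (4S)-4-isopropyl-7-methyl-4-(4,4,5,5-tetramethyl-1,3,2-dioxaborolan-2-yl)chroman-2-one | O=C1C[C@@](B3OC(C)(C)C(C)(C)O3)(C(C)C)c2ccc(C)cc2O1 | intermediate
6 | morpholine | C1COCCN1 | starting material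
7 | sodium perborate tetrahydrate (peroxoborate dimer, water of crystallisation not drawn) | [Na+].[Na+].O[B-]1(O)OO[B-](O)(O)OO1 | starting material
8 | (3S)-3-(2-hydroxy-4-methylphenyl)-4-methyl-1-(morpholin-4-yl)-3-(4,4,5,5-tetramethyl-1,3,2-dioxaborolan-2-yl)pentan-1-one | O=C(C[C@@](B2OC(C)(C)C(C)(C)O2)(C(C)C)c3ccc(C)cc3O)N4CCOCC4 | intermediate (not isolated)
9 | (3R)-3-hydroxy-3-(2-hydroxy-4-methylphenyl)-4-methyl-1-(morpholin-4-yl)pentan-1-one | O=C(C[C@@](O)(C(C)C)c1ccc(C)cc1O)N2CCOCC2 | intermediate
10 | di(propan-2-yl)silanediyl bis(trifluoromethanesulfonate) | CC(C)[Si](OS(=O)(=O)C(F)(F)F)(OS(=O)(=O)C(F)(F)F)C(C)C | starting material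
11 | 2-[(4R)-7-methyl-2,2,4-tri(propan-2-yl)-4H-1,3,2-benzodioxasilin-4-yl]-1-(morpholin-4-yl)ethan-1-one | O=C(C[C@@](O[Si](C(C)C)(C(C)C)O1)(C(C)C)c2ccc(C)cc12)N3CCOCC3 | intermediate
12 | ethylmagnesium bromide | CC[Mg]Br | starting material
13 | 1-[(4R)-7-methyl-2,2,4-tri(propan-2-yl)-4H-1,3,2-benzodioxasilin-4-yl]butan-2-one | CCC(=O)C[C@@](O[Si](C(C)C)(C(C)C)O1)(C(C)C)c2ccc(C)cc12 | intermediate
14 | 2,2,2-trifluoroethyl trifluoroacetate | FC(F)(F)COC(=O)C(F)(F)F | starting material
15 | 4-acetamidobenzenesulfonyl azide | CC(=O)Nc1ccc(cc1)S(=O)(=O)N=[N+]=[N-] | starting material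
16 | 1,1,1-trifluoro-3-methyl-5-[(4R)-7-methyl-2,2,4-tri(propan-2-yl)-4H-1,3,2-benzodioxasilin-4-yl]pentane-2,4-dione (epimers at C3) | CC(C(=O)C(F)(F)F)C(=O)C[C@@](O[Si](C(C)C)(C(C)C)O1)(C(C)C)c2ccc(C)cc12 | intermediate (not isolated)
17 | 3-diazo-1-[(4R)-7-methyl-2,2,4-tri(propan-2-yl)-4H-1,3,2-benzodioxasilin-4-yl]butan-2-one | CC(=[N+]=[N-])C(=O)C[C@@](O[Si](C(C)C)(C(C)C)O1)(C(C)C)c2ccc(C)cc12 | intermediate
18 | norcaradiene valence isomer of 19 (cyclopropane C3a–C8–C8a, diene C4=C5 and C6=C7, methyl on C8a on the five-membered-ring face of the C3 oxygen) | C[C@]12C(=O)C[C@@](O[Si](C(C)C)(C(C)C)O3)(C(C)C)[C@]14C3=CC(C)=C[C@H]24 | intermediate (not isolated)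
19 | (3R,8aR)-3,4-[di(propan-2-yl)silanediylbis(oxy)]-3-isopropyl-6,8a-dimethyl-3,8a-dihydroazulen-1(2H)-one (double bonds C3a=C4, C5=C6, C7=C8) | C1=C(C)C=C[C@@]2(C)C(=O)C[C@@](O[Si](C(C)C)(C(C)C)O3)(C(C)C)C2=C13 | intermediate
20 | (3R,3aS,8aR)-3-hydroxy-3-isopropyl-6,8a-dimethyl-2,3,3a,8a-tetrahydroazulene-1,4-dione (cis-fused) | C1=C(C)C=C[C@@]2(C)C(=O)C[C@@](O)(C(C)C)[C@H]2C1=O | intermediate (not isolated)
21 | (3R,3aR,8aR)-3-hydroxy-3-isopropyl-6,8a-dimethyl-2,3,3a,8a-tetrahydroazulene-1,4-dione (trans-fused) | C1=C(C)C=C[C@@]2(C)C(=O)C[C@@](O)(C(C)C)[C@@H]2C1=O | intermediate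
22 | (3R,3aR,8aR)-3-hydroxy-3-isopropyl-6,8a-dimethyl-2,3,3a,5,8,8a-hexahydroazulene-1,4-dione | CC1=CC[C@@]2(C)C(=O)C[C@@](O)(C(C)C)[C@@H]2C(=O)C1 | intermediate
23 | (3R,3aS,4S,8aR)-3,4-dihydroxy-3-isopropyl-6,8a-dimethyl-3,3a,4,5,8,8a-hexahydroazulen-1(2H)-one | CC1=CC[C@@]2(C)C(=O)C[C@@](O)(C(C)C)[C@@H]2[C@@H](O)C1 | intermediate
24 | 4-(chlorocarbonyl)phenyl acetate | CC(=O)Oc1ccc(cc1)C(Cl)=O | starting material
25 | (3R,3aS,4S,8aR)-3-hydroxy-3-isopropyl-6,8a-dimethyl-1-oxo-1,2,3,3a,4,5,8,8a-octahydroazulen-4-yl 4-acetoxybenzoate | CC1=CC[C@@]2(C)C(=O)C[C@@](O)(C(C)C)[C@@H]2[C@@H](OC(=O)c3ccc(OC(C)=O)cc3)C1 | intermediate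
26 | (1R,3R,3aS,4S,8aR)-1,3-dihydroxy-3-isopropyl-6,8a-dimethyl-1,2,3,3a,4,5,8,8a-octahydroazulen-4-yl 4-acetoxybenzoate | CC1=CC[C@@]2(C)[C@H](O)C[C@@](O)(C(C)C)[C@@H]2[C@@H](OC(=O)c3ccc(OC(C)=O)cc3)C1 | intermediate (not isolated)
27 | (1R,3R,3aS,4S,8aR)-1,3-dihydroxy-3-isopropyl-6,8a-dimethyl-1,2,3,3a,4,5,8,8a-octahydroazulen-4-yl 4-hydroxybenzoate | CC1=CC[C@@]2(C)[C@H](O)C[C@@](O)(C(C)C)[C@@H]2[C@@H](OC(=O)c3ccc(O)cc3)C1 | target

**Totals**

Total step count: 12. Longest linear sequence: 12 steps (from m-cresol; the route is linear).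

**Steps most likely to fail**

Step 7 (key step). The carbene may be diverted before it reaches the arene, by 1,2-hydride migration from its methyl group or by insertion into the isopropyl C–H bond, and the cycloheptatriene may rearrange to a tetralone under trace acid. Fallback, from 11 back to 19: the angular methyl is brought in after the ring expansion. Amide 11 and MeMgBr (THF, 0 °C) should give 1-[(4R)-7-methyl-2,2,4-tri(propan-2-yl)-4H-1,3,2-benzodioxasilin-4-yl]propan-2-one F1. LiN(SiMe3)2/CF3CO2CH2CF3 and then 4-acetamidobenzenesulfonyl azide/Et3N should convert it, through the trifluoroacetyl diketone F2, into the terminal diazo ketone F3, which has no hydrogen next to the carbene carbon. Rh2(OAc)4 in CH2Cl2 should then give, through the norcaradiene F4, the 8a-H azulenone F5, with C8a again fixed by the tether. KN(SiMe3)2 (THF, −78 °C) should remove the ring-fusion proton (α to the ketone and doubly allylic), and MeI should alkylate the enolate at C8a from the face opposite to the isopropyl group, which returns the route to 19.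

Step 2. Addition of the copper boryl to the fully substituted, hindered β-carbon may be slow or poorly face-selective. Fallback, from 1 back to 9: racemic construction of the carbinol and resolution. m-Cresol 1 with isobutyryl chloride/pyridine should give 3-methylphenyl 2-methylpropanoate F6. AlCl3 at 130 °C (Fries rearrangement) should convert it into 1-(2-hydroxy-4-methylphenyl)-2-methylpropan-1-one F7. Reformatsky addition of the zinc enolate from 4-(bromoacetyl)morpholine and Zn (excess, THF, reflux) should give the racemic amide F8. Preparative chromatography on a chiral stationary phase then delivers the (R)-enantiomer 9.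

Step 8. The dienol may be protonated on the wrong face and then epimerise incompletely, or the doubly activated tertiary aldol may be lost under base by retro-aldol cleavage or dehydration. Fallback, from 19 back to 21: the ketone is unveiled and equilibrated before the carbinol is freed. K2CO3 in MeOH at 0 °C should cleave only the enol Si–O bond (the enolate is a far better leaving group than the tertiary alkoxide) and equilibrate C3a while the C3 oxygen is still silylated, giving the trans-fused 3-[methoxydi(propan-2-yl)silyl]oxy dione F9, so that no free β-hydroxy ketone meets base. HF·pyridine in THF should then remove the silyl group and give 21.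

**Further compounds**

F1 | step 7 | 1-[(4R)-7-methyl-2,2,4-tri(propan-2-yl)-4H-1,3,2-benzodioxasilin-4-yl]propan-2-one | CC(=O)C[C@@](O[Si](C(C)C)(C(C)C)O1)(C(C)C)c2ccc(C)cc12
F2 | step 7 | 1,1,1-trifluoro-5-[(4R)-7-methyl-2,2,4-tri(propan-2-yl)-4H-1,3,2-benzodioxasilin-4-yl]pentane-2,4-dione | FC(F)(F)C(=O)CC(=O)C[C@@](O[Si](C(C)C)(C(C)C)O1)(C(C)C)c2ccc(C)cc12
F3 | step 7 | 1-diazo-3-[(4R)-7-methyl-2,2,4-tri(propan-2-yl)-4H-1,3,2-benzodioxasilin-4-yl]propan-2-one | [N-]=[N+]=CC(=O)C[C@@](O[Si](C(C)C)(C(C)C)O1)(C(C)C)c2ccc(C)cc12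
F4 | step 7 | norcaradiene valence isomer of F5 (cyclopropane C3a–C8–C8a, H on C8a in the place of the methyl of 18) | [C@H]12C(=O)C[C@@](O[Si](C(C)C)(C(C)C)O3)(C(C)C)[C@]14C3=CC(C)=C[C@H]24
F5 | step 7 | (3R,8aR)-3,4-[di(propan-2-yl)silanediylbis(oxy)]-3-isopropyl-6-methyl-3,8a-dihydroazulen-1(2H)-one | C1=C(C)C=C[C@H]2C(=O)C[C@@](O[Si](C(C)C)(C(C)C)O3)(C(C)C)C2=C13
F6 | step 2 | 3-methylphenyl 2-methylpropanoate | CC(C)C(=O)Oc1cccc(C)c1
F7 | step 2 | 1-(2-hydroxy-4-methylphenyl)-2-methylpropan-1-one | CC(C)C(=O)c1ccc(C)cc1O
F8 | step 2 | racemic 3-hydroxy-3-(2-hydroxy-4-methylphenyl)-4-methyl-1-(morpholin-4-yl)pentan-1-one | O=C(CC(O)(C(C)C)c1ccc(C)cc1O)N2CCOCC2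
F9 | step 8 | (3R,3aR,8aR)-3-isopropyl-3-{[methoxydi(propan-2-yl)silyl]oxy}-6,8a-dimethyl-2,3,3a,8a-tetrahydroazulene-1,4-dione | C1=C(C)C=C[C@@]2(C)C(=O)C[C@@](O[Si](OC)(C(C)C)C(C)C)(C(C)C)[C@@H]2C1=O
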